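**Assumption:** the P450 preparation is treated as a catalyst, not a starting material. The 17S sense of hydroxylation is taken from the S configuration of the 17‑hydroxyoleic acid that Starmerella yeasts build into their glycolipids.

## The problem

Hansfordiol E (12) is a 5‑alkylresorcinol with an unbranched C17 chain (C1'–C17') on ring carbon C5, a Z olefin at C8'=C9' and one stereocentre, the S methyl carbinol C16'. No ring is hard to close. The difficulty is that arene, olefin and carbinol are insulated by seven and six methylene groups, so none can direct the making of another. The olefin is isolated: its geometry must be made with full Z control or bought, because E/Z isomers of such a chain are practically inseparable. Once present it rules out Br2, I2, hydrogenation, strong Lewis or protic acids and radical conditions. The stereocentre sits at the penultimate carbon of a hydrocarbon chain, where only reagent control, the chiral pool or an enzyme can set it. The resorcinol is oxidation‑prone in base, and the usual aryl ethers come off under conditions (BBr3, hydrogenolysis) that clash with the olefin and the carbinol.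

The feature that opens the problem: ring carbon C5 together with C1'–C17' is, atom for atom, the chain of oleic acid (1). C5 is the carboxyl carbon C1, C8'=C9' is the 9Z olefin, and C16' is C17, the (ω‑1) carbon. The other five ring carbons (C4, C3, C2, C1, C6) are at the oxidation level of a polyketide triacetate unit, which is how polyketide synthases of type three assemble alkylresorcinols.

## Retrosynthesis

**12 ⇒ 9 (through 11 and 10).** No skeletal bond is cut. A carboxyl carbon is put back on ring C4 (C4 and C6 are equivalent), tied to the C3 hydroxyl as an acetonide, and the C16' hydroxyl is masked as a TBS ether. This gives benzodioxinone 9. The carboxyl is the polyketide activating group that makes the next cut unambiguous. The forward step has to open the acetonide to resorcylic acid 10, lose CO2 to silyl ether 11 and desilylate, all without touching the olefin.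

**9 ⇒ 8.** The arene bond C4a–C5 of 9 (carboxyl‑bearing carbon to chain‑bearing carbon) is cut as an aldol retron, which leads to the acyclic diketo‑dioxinone 8. The same cut in a carboxyl‑free 2,4,6‑triketone would let the α‑methylene of the chain compete with the methyl terminus and give a 4‑alkyl‑5‑methylresorcinol. A saturated‑ring precursor would need an oxidant that the olefin cannot tolerate. Precursor 8 has no arene and no phenol protecting groups. The forward reaction must cyclize in one mode only under mild base.

**8 ⇒ 4 + 6 (through 7); 6 ⇒ 5.** The C3'–C4' bond of the side chain of 8 is cut; C4' is the former carboxyl carbon of acid 4, C3' the former methyl carbon of keto‑dioxinone 6. This uses the acid carbon as the electrophile it already is (as acyl imidazole 7). A cut one bond further along would require a β‑keto acid derivative of 4 and extra steps. Acid 4 carries the olefin and the stereocentre; 6 comes in one step from commercial dioxinone 5. The forward reaction must acylate the dianion of 6 at its terminal carbon.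

**4 ⇒ 2 (through 3).** The silyl ether is removed. The dianion step needs an aprotic substrate, and the bis‑silyl derivative 3 loses its silyl ester selectively.

**2 ⇒ 1.** The C17–O bond is cut, a C–H oxidation retron. Against this stand all cuts at the olefin, which build the chain from two halves and must create the Z geometry. Here the geometry and the chain length are bought with oleic acid 1. The forward reaction must hydroxylate one unactivated methylene of eight, enantioselectively, next to an olefin; only an enzyme does this.

## Roads not taken

**Alternative 1: Wittig olefination at C8'=C9' (the obvious route).** The cut gives 8‑(3,5‑dimethoxyphenyl)octanal A1 and phosphonium salt A2, the latter built from (S)‑propylene oxide. The forward key step is a salt‑free Wittig reaction to protected olefin A3, then desilylation and demethylation to 12. The chosen plan is better for three reasons: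
- Each fragment needs its own multi‑step synthesis.
- The unstabilized ylide gives mainly, but not only, the Z olefin, and the E isomer cannot be removed.
- The aryl methyl ethers require BBr3, whose HBr endangers the olefin and the secondary alcohol.

**Alternative 2: alkyne linchpin.** The cut at C9'–C10' gives terminal alkyne A4 and iodide A5. The forward key step is acetylide alkylation to internal alkyne A6, then semi‑hydrogenation (H2, Pd/CaCO3 poisoned with Pb(OAc)2, quinoline) to A3. The Z geometry is secure, but the fragment count, the step count and the phenol deprotection problem are those of Alternative 1. The alkylation of a long‑chain acetylide with an unactivated iodide and the risk of over‑reduction add to this.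

**Alternative 3: ring built on the same oleic skeleton one oxidation level lower and aromatized late.** Acid 4 would be taken to the aldehyde oxidation level and olefinated with Ph3P=CHC(O)CH3 to enone A7. Michael addition of dimethyl malonate, Claisen closure and hydrolysis–decarboxylation would give cyclohexane‑1,3‑dione A8, and oxidative aromatization would give the resorcinol. This needs two redox adjustments that the chosen route avoids, because an acyl carbon is already at the arene oxidation level. The final oxidant (Br2, I2 or a palladium dehydrogenation catalyst) would add to or isomerize the Z olefin.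

Key step: step 1

## Route

**Step 1**
Reactants: 1 oleic acid, (9Z)-octadec-9-enoic acid
Product: 2 (9Z,17S)-17-hydroxyoctadec-9-enoic acid
Conditions: recombinant CYP52M1-type cytochrome P450 monooxygenase with its NADPH–cytochrome P450 reductase (resting whole cells or cell-free extract), air, NADP+ (cat.), glucose dehydrogenase, D-glucose, potassium phosphate buffer pH 7.5, 2% DMSO, 30 °C; then pH 3, EtOAc
Reagents that add atoms: dioxygen, O=O
Why: Enzymatic C–H hydroxylation by a cytochrome P450 monooxygenase: the heme iron takes two electrons from NADPH through the reductase, binds O2 and forms an oxoiron porphyrin radical cation (iron formally tetravalent) that abstracts a hydrogen atom from C17 and returns OH to the carbon radical on the same face (oxygen rebound). The closest known reaction type is the (ω‑1)-hydroxylation of C16–C20 fatty acids by yeast CYP52 hydroxylases, for which oleic acid is a native substrate. No ring is closed. The new stereocentre C17 is under pure catalyst control: the pocket presents only one of the two enantiotopic C17 hydrogens to the oxo ligand, and rebound with retention should give the 17S alcohol, the configuration of the hydroxy acid this enzyme class makes in nature. The step needs (ω‑1) over ω and (ω‑2) regioselectivity, C–H hydroxylation over epoxidation of C9=C10 and over allylic oxidation at C8 and C11, and a stop at the alcohol. The substrate secures this through its carboxylate and its length: bound, by analogy with other fatty-acid hydroxylases, with the carboxylate at the mouth of a narrow channel, an 18-carbon chain puts only its methyl end at the iron-oxo unit and keeps the olefin and its allylic carbons at least six carbons away, and of the two carbons in reach the secondary C17–H bond is weaker than the primary C18–H bond. The Z geometry is not touched, since nothing in the medium can isomerize an isolated olefin.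

**Step 2**
Reactants: 2 (9Z,17S)-17-hydroxyoctadec-9-enoic acid
Product: 4 (9Z,17S)-17-[(tert-butyldimethylsilyl)oxy]octadec-9-enoic acid, via bis-silyl derivative 3 (not isolated)
Conditions: TBSCl (2.5 equiv), imidazole, DMF, rt; then K2CO3, MeOH/THF/H2O, rt; then 1 M HCl to pH 4, 0 °C
Reagents that add atoms: tert-butyldimethylsilyl chloride (TBSCl), CC(C)(C)[Si](C)(C)Cl
Why: Standard silylation of alcohol and acid, then selective solvolysis of the labile silyl ester by carbonate in aqueous methanol, which leaves the secondary silyl ether; the stereocentre and the olefin are not involved.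

**Step 3**
Reactants: 5 2,2,6-trimethyl-4H-1,3-dioxin-4-one
Product: 6 2,2-dimethyl-6-(2-oxopropyl)-4H-1,3-dioxin-4-one
Conditions: LiN(SiMe3)2 (1.0 equiv), THF, −78 °C; then acetyl chloride (0.5 equiv), −78 °C
Reagents that add atoms: acetyl chloride, CC(=O)Cl
Why: γ‑Deprotonation gives the lithium dienolate of the dioxinone, which is C‑acylated at the γ‑carbon (vinylogous Claisen-type acylation); half an equivalent of acyl chloride is used because the more acidic product consumes a second equivalent of enolate.

**Step 4**
Reactants: 4 (9Z,17S)-17-[(tert-butyldimethylsilyl)oxy]octadec-9-enoic acid; 6 2,2-dimethyl-6-(2-oxopropyl)-4H-1,3-dioxin-4-one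
Product: 8 6-[(12Z,20S)-20-[(tert-butyldimethylsilyl)oxy]-2,4-dioxohenicos-12-en-1-yl]-2,2-dimethyl-4H-1,3-dioxin-4-one, via acyl imidazole 7 (not isolated)
Conditions: 4, 1,1'-carbonyldiimidazole (1.1 equiv), THF, rt; added to 6 (3 equiv) pre-treated with LiN(i-Pr)2 (6 equiv), THF, −78 °C; −78 → −30 °C; AcOH quench
Reagents that add atoms: none
Why: Claisen-type C‑acylation of a 1,3‑dicarbonyl dianion at its terminal, methyl-derived carbon by an acyl imidazole, as used to assemble diketo‑dioxinones; the excess dianion absorbs the imidazole N–H and the acidic product. The olefin and the silyl ether are inert to the amide base at low temperature.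

**Step 5**
Reactants: 8 6-[(12Z,20S)-20-[(tert-butyldimethylsilyl)oxy]-2,4-dioxohenicos-12-en-1-yl]-2,2-dimethyl-4H-1,3-dioxin-4-one
Product: 9 5-[(8Z,16S)-16-[(tert-butyldimethylsilyl)oxy]heptadec-8-en-1-yl]-7-hydroxy-2,2-dimethyl-4H-1,3-benzodioxin-4-one
Conditions: Et3N, CH2Cl2, rt
Reagents that add atoms: none
Why: Polyketide-type aldol cycloaromatization of a diketo‑dioxinone: Et3N forms the dienolate across the dioxinone, whose α‑carbon adds to the C4' ketone in a 6‑(enolexo)‑exo‑trig closure, and loss of water with enolization of the C2' ketone gives the arene. Only this carbon is acidic enough for Et3N, so the α‑methylene of the chain cannot compete and the 1,3,5 pattern is fixed.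

**Step 6**
Reactants: 9 5-[(8Z,16S)-16-[(tert-butyldimethylsilyl)oxy]heptadec-8-en-1-yl]-7-hydroxy-2,2-dimethyl-4H-1,3-benzodioxin-4-one
Product: 12 Hansfordiol E, via resorcylic acid 10 (not isolated), via silyl ether 11 (not isolated)
Conditions: KOH, EtOH/H2O (degassed), 90 °C, Ar; then 3 M HCl to pH 1, 50 °C
Reagents that add atoms: none
Why: Hydroxide opens the acetonide of the salicylate to the 6‑alkyl‑β‑resorcylate, which loses CO2 on heating through its keto tautomer (a vinylogous β‑keto acid), as in the hydrolysis–decarboxylation of olivetolate-type esters; aqueous HCl then cleaves the secondary silyl ether. Neither stage should affect the isolated Z olefin or the configuration at C16'.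

## Compound list

1 | oleic acid, (9Z)-octadec-9-enoic acid | CCCCCCCC/C=C\CCCCCCCC(=O)O | starting material
2 | (9Z,17S)-17-hydroxyoctadec-9-enoic acid | C[C@H](O)CCCCCC/C=C\CCCCCCCC(=O)O | intermediate
3 | tert-butyldimethylsilyl (9Z,17S)-17-[(tert-butyldimethylsilyl)oxy]octadec-9-enoate | C[C@H](O[Si](C)(C)C(C)(C)C)CCCCCC/C=C\CCCCCCCC(=O)O[Si](C)(C)C(C)(C)C | intermediate
4 | (9Z,17S)-17-[(tert-butyldimethylsilyl)oxy]octadec-9-enoic acid | C[C@H](O[Si](C)(C)C(C)(C)C)CCCCCC/C=C\CCCCCCCC(=O)O | intermediate
5 | 2,2,6-trimethyl-4H-1,3-dioxin-4-one | CC1=CC(=O)OC(C)(C)O1 | starting material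
6 | 2,2-dimethyl-6-(2-oxopropyl)-4H-1,3-dioxin-4-one | CC(=O)CC1=CC(=O)OC(C)(C)O1 | intermediate
7 | (9Z,17S)-17-[(tert-butyldimethylsilyl)oxy]-1-(1H-imidazol-1-yl)octadec-9-en-1-one | C[C@H](O[Si](C)(C)C(C)(C)C)CCCCCC/C=C\CCCCCCCC(=O)n1ccnc1 | intermediate
8 | 6-[(12Z,20S)-20-[(tert-butyldimethylsilyl)oxy]-2,4-dioxohenicos-12-en-1-yl]-2,2-dimethyl-4H-1,3-dioxin-4-one | C[C@H](O[Si](C)(C)C(C)(C)C)CCCCCC/C=C\CCCCCCCC(=O)CC(=O)CC1=CC(=O)OC(C)(C)O1 | intermediate
9 | 5-[(8Z,16S)-16-[(tert-butyldimethylsilyl)oxy]heptadec-8-en-1-yl]-7-hydroxy-2,2-dimethyl-4H-1,3-benzodioxin-4-one | C[C@H](O[Si](C)(C)C(C)(C)C)CCCCCC/C=C\CCCCCCCc1cc(O)cc2OC(C)(C)OC(=O)c12 | intermediate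
10 | 2-[(8Z,16S)-16-[(tert-butyldimethylsilyl)oxy]heptadec-8-en-1-yl]-4,6-dihydroxybenzoic acid | C[C@H](O[Si](C)(C)C(C)(C)C)CCCCCC/C=C\CCCCCCCc1cc(O)cc(O)c1C(=O)O | intermediate
11 | 5-[(8Z,16S)-16-[(tert-butyldimethylsilyl)oxy]heptadec-8-en-1-yl]benzene-1,3-diol | C[C@H](O[Si](C)(C)C(C)(C)C)CCCCCC/C=C\CCCCCCCc1cc(O)cc(O)c1 | intermediate
12 | Hansfordiol E, 5-[(8Z,16S)-16-hydroxyheptadec-8-en-1-yl]benzene-1,3-diol | C[C@H](O)CCCCCC/C=C\CCCCCCCc1cc(O)cc(O)c1 | target

## Step count and risks

Total step count: 6. Longest linear sequence: 5 (steps 1, 2, 4, 5, 6); step 3 is a one-step side branch to building block 6.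

**Step 1 (key step).** The most likely failure is a spread of hydroxylation over C18, C17 and C16, together with low turnover. The soap-like substrate is poorly available to the enzyme, and uncoupled oxygen reduction wastes the cofactor. Fallback by chemical synthesis: it does not set out from 1 but replaces it by commercial (S)-propylene oxide and methyl dec-9-enoate, and it comes back to the route at compound 2. (S)-Propylene oxide is opened at its CH2 terminus by hept-6-enylmagnesium bromide with CuBr·SMe2 (cat.) to give (S)-dec-9-en-2-ol F1. Cross-metathesis of F1 with excess methyl dec-9-enoate over a Z-selective cyclometalated Grubbs catalyst (ruthenium N-adamantyl-NHC chelate with nitrate ligand) gives methyl (9Z,17S)-17-hydroxyoctadec-9-enoate F2. LiOH in THF/H2O then gives acid 2.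

**Step 4.** The dianion may transfer a proton to the enolizable acyl imidazole, or react at oxygen or twice, instead of undergoing one C‑acylation. Fallback: it sets out from compound 4 (through 7) and comes back at compound 10 inside step 6, by-passing 6, 8 and 9. The dianion of commercial 4-hydroxy-6-methyl-2H-pyran-2-one (LiN(i-Pr)2, THF, −78 °C) is acylated at its 6-methyl carbon by 7 to give 4-hydroxy-6-[(10Z,18S)-18-[(tert-butyldimethylsilyl)oxy]-2-oxononadec-10-en-1-yl]-2H-pyran-2-one F3. Warm aqueous KOH opens the lactone to the 3,5,7-trioxo carboxylate, which closes by the same aldol mode to resorcylic acid 10.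

**Step 5.** Cyclization through oxygen to a 4-pyranone, or thermal loss of acetone from the dioxinone, may overtake the carbon aldol. Fallback: it sets out from compound 8 and comes back at compound 10. Heating 8 in toluene with MeOH at 110 °C releases the acylketene, which is trapped as methyl (15Z,23S)-23-[(tert-butyldimethylsilyl)oxy]-3,5,7-trioxotetracos-15-enoate F4. Cs2CO3 in MeOH, then AcOH, closes the doubly activated C2 onto the C7 ketone to give methyl 2-[(8Z,16S)-16-[(tert-butyldimethylsilyl)oxy]heptadec-8-en-1-yl]-4,6-dihydroxybenzoate F5. The KOH of step 6 hydrolyses F5 to 10.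

**Step 6.** Decarboxylation may stall at the resorcylate, the resorcinolate may be oxidized by traces of air in hot alkali, or the warm acid may begin to move the olefin. Fallback: it sets out from compound 9 and comes back at compound 12. LiOH in THF/H2O at 40 °C gives acid 10, now isolated. Bu4NF in THF removes the silyl ether to give 2,4-dihydroxy-6-[(8Z,16S)-16-hydroxyheptadec-8-en-1-yl]benzoic acid F6. Metal-mediated protodecarboxylation (Ag2CO3 cat., AcOH, DMSO, 120 °C) then gives 12 under nearly neutral conditions.

## Further compounds

F1 | step 1 | (S)-dec-9-en-2-ol | C[C@H](O)CCCCCCC=C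
F2 | step 1 | methyl (9Z,17S)-17-hydroxyoctadec-9-enoate | C[C@H](O)CCCCCC/C=C\CCCCCCCC(=O)OC
F3 | step 4 | 4-hydroxy-6-[(10Z,18S)-18-[(tert-butyldimethylsilyl)oxy]-2-oxononadec-10-en-1-yl]-2H-pyran-2-one | C[C@H](O[Si](C)(C)C(C)(C)C)CCCCCC/C=C\CCCCCCCC(=O)CC1=CC(O)=CC(=O)O1
F4 | step 5 | methyl (15Z,23S)-23-[(tert-butyldimethylsilyl)oxy]-3,5,7-trioxotetracos-15-enoate | C[C@H](O[Si](C)(C)C(C)(C)C)CCCCCC/C=C\CCCCCCCC(=O)CC(=O)CC(=O)CC(=O)OC
F5 | step 5 | methyl 2-[(8Z,16S)-16-[(tert-butyldimethylsilyl)oxy]heptadec-8-en-1-yl]-4,6-dihydroxybenzoate | C[C@H](O[Si](C)(C)C(C)(C)C)CCCCCC/C=C\CCCCCCCc1cc(O)cc(O)c1C(=O)OC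
F6 | step 6 | 2,4-dihydroxy-6-[(8Z,16S)-16-hydroxyheptadec-8-en-1-yl]benzoic acid | C[C@H](O)CCCCCC/C=C\CCCCCCCc1cc(O)cc(O)c1C(=O)O
A1 | alternative 1 | 8-(3,5-dimethoxyphenyl)octanal | COc1cc(CCCCCCCC=O)cc(OC)c1
A2 | alternative 1 | [(8S)-8-[(tert-butyldimethylsilyl)oxy]nonyl]triphenylphosphonium bromide | C[C@H](O[Si](C)(C)C(C)(C)C)CCCCCCC[P+](c1ccccc1)(c1ccccc1)c1ccccc1.[Br-]
A3 | alternative 1 | tert-butyl{[(2S,9Z)-17-(3,5-dimethoxyphenyl)heptadec-9-en-2-yl]oxy}dimethylsilane | C[C@H](O[Si](C)(C)C(C)(C)C)CCCCCC/C=C\CCCCCCCc1cc(OC)cc(OC)c1
A4 | alternative 2 | 1,3-dimethoxy-5-(non-8-yn-1-yl)benzene | C#CCCCCCCCc1cc(OC)cc(OC)c1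
A5 | alternative 2 | tert-butyl{[(2S)-8-iodooctan-2-yl]oxy}dimethylsilane | C[C@H](O[Si](C)(C)C(C)(C)C)CCCCCCI
A6 | alternative 2 | tert-butyl{[(2S)-17-(3,5-dimethoxyphenyl)heptadec-9-yn-2-yl]oxy}dimethylsilane | C[C@H](O[Si](C)(C)C(C)(C)C)CCCCCCC#CCCCCCCCc1cc(OC)cc(OC)c1
A7 | alternative 3 | (3E,12Z,20S)-20-[(tert-butyldimethylsilyl)oxy]henicosa-3,12-dien-2-one | C[C@H](O[Si](C)(C)C(C)(C)C)CCCCCC/C=C\CCCCCCC/C=C/C(C)=O
A8 | alternative 3 | 5-[(8Z,16S)-16-[(tert-butyldimethylsilyl)oxy]heptadec-8-en-1-yl]cyclohexane-1,3-dione | C[C@H](O[Si](C)(C)C(C)(C)C)CCCCCC/C=C\CCCCCCCC1CC(=O)CC(=O)C1
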